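**Direct plan and its weak points**

A direct plan would make ring A first: a 4-hydroxy-2-pyranone would be C,C-diprenylated to pyrandione A1, A1 isomerised by alkoxide to the carbocyclic trione A2, and A2 converted into its methyl enol ether A3.
A3 would then be C-acylated with the (R)-configured silyloxy acid A4, desilylated to hydroxy ketone A5, and ring C closed last by a Mitsunobu etherification with inversion.
- The alkoxide-induced isomerisation of the pyrandione into the carbocycle would spend lactone opening and Claisen closure on one C–C bond and expose a non-enolisable 2,2-dialkyl-1,3-dione to retro-Claisen cleavage.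
- The O-to-C acyl migration that attaches the side chain would compete with simple cleavage of the enol ester.
- The Mitsunobu closure of a benzylic β-hydroxy ketone would set the only stereocentre by inversion on the last intermediate, where dehydration to the cinnamoyl compound and SN1 leakage would erode it.

**Plan of the new route**

The retrosynthesis cuts C4a–C5 and C8–C8a of ring A in one operation; ring C arises first, ring A last.
The enabling feature is the polarity of ring A: C5 (carboxyl level) and C8 (α to the C7 ketone) form a 1,4-dipole across C6–C7, and the C4a=C8a enol-ether bond shared with ring C is its nucleophile/electrophile counterpart.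
The dipole is stored as cyclobutanone 16, whose strained C5–C8 bond is absent from the target, and is released by a Lewis acid onto the cyclic ketene acetal 8 (ring C).
C2 comes from (S)-3-hydroxy-3-phenylpropanoic acid and its C–O bond is never broken, so no inversion step exists.
No heterocycle-to-carbocycle isomerisation and no acyl migration occur; the methoxy group and both prenyl groups arrive inside the four-carbon unit, so enol-ether and C6/C8 regiochemistry are not in question.

Key step: step 7

Assumption: the two ring-fusion centres of cycloadduct 17 are left undefined, since both become sp2 in the same flask.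

**Route**

Step 1
Reactants: 1 (S)-3-hydroxy-3-phenylpropanoic acid
Product: 3 (S)-3-[(tert-butyldimethylsilyl)oxy]-3-phenylpropanoic acid, via bis-silyl compound 2 (not isolated)
Conditions: TBSCl (2.4 equiv), imidazole (5 equiv), DMF, rt; then K2CO3 (1.5 equiv), MeOH–THF–H2O, rt; 1 M HCl to pH 3, 0 °C
Reagents that add atoms: tert-butyldimethylsilyl chloride, CC(C)(C)[Si](C)(C)Cl
Why: Silylation of hydroxyl and carboxyl groups followed by selective carbonate hydrolysis of the labile silyl ester is the standard way to a silyl-protected β-hydroxy acid; the stereocentre is not involved and stays S.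

Step 2
Reactants: 3 (S)-3-[(tert-butyldimethylsilyl)oxy]-3-phenylpropanoic acid; 4 1,1-dimethoxyethene
Product: 6 (5S)-5-[(tert-butyldimethylsilyl)oxy]-1,1-dimethoxy-5-phenylpent-1-en-3-one, via acid chloride 5 (not isolated)
Conditions: 1-chloro-N,N,2-trimethylprop-1-en-1-amine (1.1 equiv), CH2Cl2, 0 °C → rt; then 4 (1.5 equiv), pyridine (1.5 equiv), 0 °C → rt
Reagents that add atoms: none
Why: The α-chloroenamine should give the acid chloride without free HCl, so the silyl ether survives, and the ketene acetal is then C-acylated at its nucleophilic methylene carbon (acylation of ketene acetals), pyridine removing the proton from the dialkoxycarbenium intermediate; the stereocentre is remote.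

Step 3
Reactants: 6 (5S)-5-[(tert-butyldimethylsilyl)oxy]-1,1-dimethoxy-5-phenylpent-1-en-3-one
Product: 8 (2S)-6-methoxy-2-phenyl-2,3-dihydro-4H-pyran-4-one, via hydroxy ketene acetal 7 (not isolated)
Conditions: HF·pyridine, pyridine, THF, 0 °C → rt; NaHCO3 work-up; then PPTS (5 mol %), 4 Å MS, CH2Cl2, rt
Reagents that add atoms: none
Why: Desilylation frees the carbinol, which under mild acid should add to the protonated ketene acetal (dialkoxycarbenium ion at C8a, 6-exo-trig) and lose methanol to the sieves, an intramolecular transacetalisation of an α-oxo ketene acetal that closes ring C; the C2–O bond is not broken, so C2 stays S.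

Step 4
Reactants: 9 dimethyl malonate; 10 1-bromo-3-methylbut-2-ene (prenyl bromide, 2.3 equiv)
Product: 11 dimethyl 2,2-bis(3-methylbut-2-en-1-yl)propanedioate
Conditions: NaH (2.3 equiv), THF–DMF, 0 → 60 °C
Reagents that add atoms: none
Why: Double SN2 C-alkylation of the soft malonate anion at the primary carbon of prenyl bromide (malonic ester synthesis) puts both prenyl groups on the future C8 before any ring exists, so no C6/C8 or C/O selectivity can arise.

Step 5
Reactants: 11 dimethyl 2,2-bis(3-methylbut-2-en-1-yl)propanedioate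
Product: 13 5-methyl-2-(3-methylbut-2-en-1-yl)hex-4-enoic acid, via diacid 12 (not isolated)
Conditions: KOH (6 equiv), EtOH–H2O, reflux; 1 M HCl to pH 2, 0 °C; then xylene–pyridine (10:1), 140 °C
Reagents that add atoms: potassium hydroxide, [K+].[OH-]
Why: Saponification and thermal decarboxylation of the geminal diacid (malonic ester synthesis); the pyridine buffer should keep the medium from protonating the trisubstituted alkenes, so lactonisation onto a prenyl group is not expected.

Step 6
Reactants: 13 5-methyl-2-(3-methylbut-2-en-1-yl)hex-4-enoic acid; 4 1,1-dimethoxyethene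
Product: 16 3,3-dimethoxy-2,2-bis(3-methylbut-2-en-1-yl)cyclobutan-1-one, via acid chloride 14 (not isolated), via ketene 15 (not isolated)
Conditions: 1-chloro-N,N,2-trimethylprop-1-en-1-amine (1.1 equiv), CH2Cl2, 0 °C → rt; evaporate; Et3N (1.5 equiv), toluene, 80 °C; filter under argon; then 4 (2 equiv), MeCN, rt; Et3N-deactivated silica
Reagents that add atoms: none
Why: Dehydrochlorination of the α,α-dialkyl acid chloride gives the dialkylketene, which should undergo the known stepwise [2+2] cycloaddition with the ketene acetal: the methylene carbon of 4 bonds to the ketene carbonyl carbon (C6–C7) and the zwitterion collapses between the diprenyl carbon and the dimethoxy carbon, forming the C5–C8 bond that the target does not contain.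

Step 7
Reactants: 16 3,3-dimethoxy-2,2-bis(3-methylbut-2-en-1-yl)cyclobutan-1-one (1.1 equiv); 8 (2S)-6-methoxy-2-phenyl-2,3-dihydro-4H-pyran-4-one
Product: 18 griffinone A, (2S)-5-methoxy-8,8-bis(3-methylbut-2-en-1-yl)-2-phenyl-2,3-dihydro-4H-chromene-4,7(8H)-dione, via trimethoxy cycloadduct 17 (not isolated)
Conditions: Me3SiOTf (20 mol %), 4 Å MS, CH2Cl2, −78 → −20 °C; pyridine, then aq. NaHCO3
Reagents that add atoms: none
Why: Proposed new method: the silyl triflate binds the carbonyl oxygen of 16, and the push of the two methoxy groups at C5 with the pull of the silylated carbonyl cleaves the strained C5–C8 bond to a 1,4-dipole (silyl enol ether C8=C7, dimethoxycarbenium ion at C5); C4a of 8, the only nucleophilic carbon of the ketene acetal, attacks C5, the cyclic dialkoxycarbenium ion so formed at C8a is captured by C8, and two acid-catalysed losses of methanol from 17 (C8a–OMe with H-4a, C5–OMe with H-6) should give the conjugated vinylogous ester 18. The closest known reaction type is the Lewis-acid-catalysed formal [4+2] cycloaddition of 3-alkoxycyclobutanones with silyl enol ethers, allylsilanes and carbonyl compounds; new here are the 3,3-dialkoxy donor and an α-oxo ketene acetal as the two-carbon partner. Ring A closes in the second C–C bond formation, a 6-(enolendo)-exo-trig attack of the enol ether carbon C8 on the C8a oxocarbenium ion, while ring C is already in place. No new stereocentre survives (C4a and C8a of 17 become sp2), and C2 should keep its S configuration because no base is present and the C2–O1 bond is not touched. The step needs cleavage of C5–C8 and not of C5–C6, which the tetrasubstituted enol ether and the relief of the gem-diprenyl compression should secure, and C- and not O-capture of the carbenium ion, which is expected because attack by the carbonyl oxygen of 8 gives an ortho ester that re-ionises whereas C4a–C5 bond formation is irreversible. The regiochemistry is fixed by polarity at both ends, electrophilic C5 with C4a and nucleophilic C8 with C8a, whichever bond forms first, so the diprenyl carbon can only end next to the O1-bearing carbon and the methoxy group at C5.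

**Compound list**

1 | (S)-3-hydroxy-3-phenylpropanoic acid | OC(=O)C[C@@H](c1ccccc1)O | starting material
2 | tert-butyldimethylsilyl (S)-3-[(tert-butyldimethylsilyl)oxy]-3-phenylpropanoate | CC(C)(C)[Si](C)(C)OC(=O)C[C@@H](c1ccccc1)O[Si](C)(C)C(C)(C)C | intermediate
3 | (S)-3-[(tert-butyldimethylsilyl)oxy]-3-phenylpropanoic acid | OC(=O)C[C@@H](c1ccccc1)O[Si](C)(C)C(C)(C)C | intermediate
4 | 1,1-dimethoxyethene | COC(=C)OC | starting material
5 | (S)-3-[(tert-butyldimethylsilyl)oxy]-3-phenylpropanoyl chloride | ClC(=O)C[C@@H](c1ccccc1)O[Si](C)(C)C(C)(C)C | intermediate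
6 | (5S)-5-[(tert-butyldimethylsilyl)oxy]-1,1-dimethoxy-5-phenylpent-1-en-3-one | COC(OC)=CC(=O)C[C@@H](c1ccccc1)O[Si](C)(C)C(C)(C)C | intermediate
7 | (5S)-5-hydroxy-1,1-dimethoxy-5-phenylpent-1-en-3-one | COC(OC)=CC(=O)C[C@@H](c1ccccc1)O | intermediate
8 | (2S)-6-methoxy-2-phenyl-2,3-dihydro-4H-pyran-4-one | COC1=CC(=O)C[C@@H](c2ccccc2)O1 | intermediate
9 | dimethyl malonate | COC(=O)CC(=O)OC | starting material
10 | 1-bromo-3-methylbut-2-ene (prenyl bromide) | CC(C)=CCBr | starting material
11 | dimethyl 2,2-bis(3-methylbut-2-en-1-yl)propanedioate | COC(=O)C(CC=C(C)C)(CC=C(C)C)C(=O)OC | intermediate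
12 | 2,2-bis(3-methylbut-2-en-1-yl)propanedioic acid | OC(=O)C(CC=C(C)C)(CC=C(C)C)C(O)=O | intermediate
13 | 5-methyl-2-(3-methylbut-2-en-1-yl)hex-4-enoic acid | CC(C)=CCC(CC=C(C)C)C(O)=O | intermediate
14 | 5-methyl-2-(3-methylbut-2-en-1-yl)hex-4-enoyl chloride | CC(C)=CCC(CC=C(C)C)C(Cl)=O | intermediate
15 | 5-methyl-2-(3-methylbut-2-en-1-yl)hexa-1,4-dien-1-one (bis(3-methylbut-2-en-1-yl)ketene) | CC(C)=CCC(CC=C(C)C)=C=O | intermediate
16 | 3,3-dimethoxy-2,2-bis(3-methylbut-2-en-1-yl)cyclobutan-1-one | COC1(OC)CC(=O)C1(CC=C(C)C)CC=C(C)C | intermediate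
17 | (2S)-5,5,8a-trimethoxy-8,8-bis(3-methylbut-2-en-1-yl)-2-phenyl-2,3,4a,5,6,8a-hexahydro-4H-chromene-4,7(8H)-dione (ring-fusion isomers) | COC1(OC)CC(=O)C(CC=C(C)C)(CC=C(C)C)C2(OC)O[C@H](c3ccccc3)CC(=O)C12 | intermediate
18 | griffinone A, (2S)-5-methoxy-8,8-bis(3-methylbut-2-en-1-yl)-2-phenyl-2,3-dihydro-4H-chromene-4,7(8H)-dione | COC1=CC(=O)C(CC=C(C)C)(CC=C(C)C)C2=C1C(=O)C[C@@H](c1ccccc1)O2 | target

**Step count and risks**

Total step count: 7. Longest linear sequence: 4 steps (steps 4, 5, 6, 7; the branch of steps 1, 2, 3, 7 is equally long).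

Steps most likely to fail:

1. Step 7. The carbenium end of the opened cyclobutanone may be captured by a prenyl double bond or held as O-adducts faster than C4a attacks. The acid set free may also cyclise a prenyl group onto the enol oxygen or ionise the benzylic C2–O1 bond, with loss of configurational purity. The fallback uses known reactions only and closes ring A by a Dieckmann condensation; it sets out from 8 and 13 and returns at 18. Ketene acetal 8 would be C-acetylated at C4a (acetyl chloride, pyridine, CH2Cl2, 0 °C) to (2S)-5-acetyl-6-methoxy-2-phenyl-2,3-dihydro-4H-pyran-4-one F1. Acid 13 would be esterified (Me3SiCHN2, MeOH–toluene) to methyl 5-methyl-2-(3-methylbut-2-en-1-yl)hex-4-enoate F2. The lithium enolate of F2 (LiN(iPr)2, THF, −78 °C) would displace the methoxy group at C8a of F1 by conjugate addition–elimination to give methyl 2-[(2S)-5-acetyl-4-oxo-2-phenyl-3,4-dihydro-2H-pyran-6-yl]-5-methyl-2-(3-methylbut-2-en-1-yl)hex-4-enoate F3. LiN(SiMe3)2 (THF, −78 → 0 °C) would close ring A by attack of the acetyl enolate on the ester (C6–C7 bond) to give (2S)-5-hydroxy-8,8-bis(3-methylbut-2-en-1-yl)-2-phenyl-2,3-dihydro-4H-chromene-4,7(8H)-dione F4. Me3SiCHN2 in MeOH–toluene should then methylate the less hindered O5 (O7 is flanked by the quaternary C8) and return to 18.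

2. Step 6. Dehydrochlorination of the hindered acid chloride may be slower than direct C-acylation of the ketene acetal, and the donor–acceptor cyclobutanone may open to its acyclic isomer on handling. The fallback makes that acyclic isomer on purpose; it sets out from 14 and returns at 18. Acid chloride 14 and 4 with pyridine (CH2Cl2, 0 °C) would give 1,1-dimethoxy-7-methyl-4-(3-methylbut-2-en-1-yl)octa-1,6-dien-3-one F5. Me3SiOTf/Et3N (Et2O, 0 °C) would convert it into the silyl dienol ether [1,1-dimethoxy-7-methyl-4-(3-methylbut-2-en-1-yl)octa-1,3,6-trien-3-yl]oxy(trimethyl)silane F6. F6 would be joined with 8 under Me3SiOTf (CH2Cl2, −78 °C) by Mukaiyama–Michael addition of C8 to C8a and closure of C4a onto the dimethoxycarbenium ion at C5, which reaches 18 without the cyclobutanone.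

3. Step 3. The ketene acetal may be hydrolysed to the β-keto ester and lactonise to the pyran-2,4-dione, or the benzylic carbinol may dehydrate under acid. The fallback sets the stereocentre by catalysis instead of carrying it from the chiral pool; it sets out from 4 and returns at 8. Acetyl chloride and 4 with pyridine would give 4,4-dimethoxybut-3-en-2-one F7, and Me3SiOTf/Et3N its silyl dienol ether [(4,4-dimethoxybuta-1,3-dien-2-yl)oxy]trimethylsilane F8. A hetero-Diels–Alder reaction of F8 with benzaldehyde under Ti(OiPr)4 and the BINOL antipode that delivers the 2S product, followed by loss of methoxytrimethylsilane on work-up with trifluoroacetic acid, would give 8.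

**Further compounds**

F1 | step 7 | (2S)-5-acetyl-6-methoxy-2-phenyl-2,3-dihydro-4H-pyran-4-one | COC1=C(C(C)=O)C(=O)C[C@@H](c2ccccc2)O1
F2 | step 7 | methyl 5-methyl-2-(3-methylbut-2-en-1-yl)hex-4-enoate | COC(=O)C(CC=C(C)C)CC=C(C)C
F3 | step 7 | methyl 2-[(2S)-5-acetyl-4-oxo-2-phenyl-3,4-dihydro-2H-pyran-6-yl]-5-methyl-2-(3-methylbut-2-en-1-yl)hex-4-enoate | COC(=O)C(CC=C(C)C)(CC=C(C)C)C1=C(C(C)=O)C(=O)C[C@@H](c2ccccc2)O1
F4 | step 7 | (2S)-5-hydroxy-8,8-bis(3-methylbut-2-en-1-yl)-2-phenyl-2,3-dihydro-4H-chromene-4,7(8H)-dione | OC1=CC(=O)C(CC=C(C)C)(CC=C(C)C)C2=C1C(=O)C[C@@H](c1ccccc1)O2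
F5 | step 6 | 1,1-dimethoxy-7-methyl-4-(3-methylbut-2-en-1-yl)octa-1,6-dien-3-one | COC(OC)=CC(=O)C(CC=C(C)C)CC=C(C)C
F6 | step 6 | [1,1-dimethoxy-7-methyl-4-(3-methylbut-2-en-1-yl)octa-1,3,6-trien-3-yl]oxy(trimethyl)silane | COC(OC)=CC(O[Si](C)(C)C)=C(CC=C(C)C)CC=C(C)C
F7 | step 3 | 4,4-dimethoxybut-3-en-2-one | COC(OC)=CC(C)=O
F8 | step 3 | [(4,4-dimethoxybuta-1,3-dien-2-yl)oxy]trimethylsilane | COC(OC)=CC(=C)O[Si](C)(C)C
A1 | direct plan | 6-methyl-3,3-bis(3-methylbut-2-en-1-yl)-2H-pyran-2,4(3H)-dione | CC1=CC(=O)C(CC=C(C)C)(CC=C(C)C)C(=O)O1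
A2 | direct plan | 2,2-bis(3-methylbut-2-en-1-yl)cyclohexane-1,3,5-trione | O=C1CC(=O)C(CC=C(C)C)(CC=C(C)C)C(=O)C1
A3 | direct plan | 5-methoxy-2,2-bis(3-methylbut-2-en-1-yl)cyclohex-4-ene-1,3-dione | COC1=CC(=O)C(CC=C(C)C)(CC=C(C)C)C(=O)C1
A4 | direct plan | (R)-3-[(tert-butyldimethylsilyl)oxy]-3-phenylpropanoic acid | OC(=O)C[C@@H](O[Si](C)(C)C(C)(C)C)c1ccccc1
A5 | direct plan | 5-hydroxy-4-[(3R)-3-hydroxy-3-phenylpropanoyl]-3-methoxy-6,6-bis(3-methylbut-2-en-1-yl)cyclohexa-2,4-dien-1-one | COC1=CC(=O)C(CC=C(C)C)(CC=C(C)C)C(O)=C1C(=O)C[C@@H](O)c1ccccc1
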